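**Plan**
Cuts: the three aryl OH groups go back to methyl ethers and the C6 formyl group to a methyl ester. The benzo ring is then opened at C3a–C4, the C6–C7 bond is cut as an alkene condensation, and finally the C2–aryl and C3–aryl bonds are cut.
Enabling feature: in the benzofuran (O1, C2, C3, C3a, C4–C7, C7a) the benzo ring bears OH on C4, next to fusion carbon C3a, and the formyl carbon on C6, meta to it. The four carbons of a succinate map onto C4, C5, C6 and the formyl carbon. A furaldehyde carbon maps onto C7, and furan C2/C3 map onto C7a/C3a.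
Forward order: the furan ring is bought, arylated at its C5 and then at its C4, and extended by a Stobbe condensation. The benzo ring is closed last, onto the furan β-carbon, and reduction, oxidation and demethylation follow.
Stereochemistry: the target has no stereocentre. The only stereoelement of the route is the E geometry of the half-ester alkene, which is set in the Stobbe elimination.

Key step: step 4

Remark: the Stobbe lactone and the dienone formed on ring closure are transient and lose their sp3 centres in the same flask, so their SMILES carry no stereodescriptors.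

Step 1
Reactants: 1 4,5-dibromofuran-2-carbaldehyde; 2 4-methoxyphenylboronic acid (1.05 equiv)
Product: 3 4-bromo-5-(4-methoxyphenyl)furan-2-carbaldehyde
Conditions: Pd(PPh3)4 (cat.), K2CO3, 1,4-dioxane–H2O, 80 °C
Reagents that add atoms: none
Why: Site-selective Suzuki–Miyaura coupling, in which zerovalent palladium should insert first into the C5–Br bond because it lies α to the ring oxygen and is conjugated with the formyl group, so one equivalent of 2 should leave the C4 bromide in place.

Step 2
Reactants: 3 4-bromo-5-(4-methoxyphenyl)furan-2-carbaldehyde; 4 3,5-dimethoxyphenylboronic acid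
Product: 5 4-(3,5-dimethoxyphenyl)-5-(4-methoxyphenyl)furan-2-carbaldehyde
Conditions: Pd(OAc)2 (cat.), SPhos, K3PO4, toluene–H2O, 90 °C
Reagents that add atoms: none
Why: Second Suzuki–Miyaura coupling, in which the electron-rich, bulky biarylphosphine should speed oxidative addition into the slower, aryl-flanked β-bromide, while the aldehyde tolerates the phosphate base.

Step 3
Reactants: 5 4-(3,5-dimethoxyphenyl)-5-(4-methoxyphenyl)furan-2-carbaldehyde; 6 dimethyl succinate
Product: 8 (3E)-4-[4-(3,5-dimethoxyphenyl)-5-(4-methoxyphenyl)furan-2-yl]-3-(methoxycarbonyl)but-3-enoic acid, via paraconate lactone 7 (not isolated)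
Conditions: t-BuOK, t-BuOH, reflux; then aq HCl
Reagents that add atoms: none
Why: Stobbe condensation, in which the succinate enolate adds to the non-enolisable aldehyde, the alkoxide lactonises onto the far ester to give 7, and irreversible E1cB opening of 7 should give the carboxylate of 8 mainly as the E isomer, with the furyl group trans to the conjugated ester.

Step 4
Reactants: 8 (3E)-4-[4-(3,5-dimethoxyphenyl)-5-(4-methoxyphenyl)furan-2-yl]-3-(methoxycarbonyl)but-3-enoic acid
Product: 13 methyl 4-acetoxy-3-(3,5-dimethoxyphenyl)-2-(4-methoxyphenyl)-1-benzofuran-6-carboxylate, via mixed anhydride 9 (not isolated), via dienyl ketene 10 (not isolated), via 3aH-dienone 11 (not isolated), via free phenol 12 (not isolated)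
Conditions: Ac2O, NaOAc, reflux (ca. 140 °C)
Reagents that add atoms: acetic anhydride, CC(=O)OC(C)=O
Why: Acetic anhydride converts the acid of 8 into mixed anhydride 9, from which acetate removes an α-proton and acetic acid is expelled to leave dienyl ketene 10. In 10 the ketene C=C, the side-chain alkene and the furan C2=C3 bond form a hexatriene that should close by a thermal, disrotatory six-electron electrocyclisation, joining the ketene carbon to the furan β-carbon (the C3a–C4 bond) and closing the six-membered benzo ring as dienone 11. Loss of the C3a proton aromatises 11 to phenol 12, which the medium acetylates to 13, so the sp3 centre of 11 is erased and no stereocentre needs control. The closest known reaction type is the Ac2O–NaOAc ring closure of Stobbe half-esters, which gives 4-acetoxy-2-naphthoates from arylmethylidene and 4-acetoxybenzofuran-6-carboxylates from furylmethylidene succinic half-esters, and a 6-exo-trig Friedel–Crafts acylation of the furan by 9 would end at the same product. Regioselectivity is fixed by the substrate, because C3 is the only unsubstituted furan carbon and the only one the acyl carbon can reach, which places the oxygen on C4 and the ester on C6. The closure needs the furyl group cis to the CH2CO2H arm, which is the E geometry of 8, and any Z isomer cannot reach C3 and should either equilibrate in the hot acetate medium or be removed when 13 is purified.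

Step 5
Reactants: 13 methyl 4-acetoxy-3-(3,5-dimethoxyphenyl)-2-(4-methoxyphenyl)-1-benzofuran-6-carboxylate
Product: 14 3-(3,5-dimethoxyphenyl)-6-(hydroxymethyl)-2-(4-methoxyphenyl)-1-benzofuran-4-ol
Conditions: LiAlH4, THF, 0 °C to rt; aqueous work-up
Reagents that add atoms: none
Why: Complex-hydride ester reduction, which should take the methyl ester to the benzylic alcohol and cleave the aryl acetate to the phenol in the same operation, so no separate deacetylation is needed, while the aryl methyl ethers and the benzofuran are inert.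

Step 6
Reactants: 14 3-(3,5-dimethoxyphenyl)-6-(hydroxymethyl)-2-(4-methoxyphenyl)-1-benzofuran-4-ol
Product: 15 3-(3,5-dimethoxyphenyl)-4-hydroxy-2-(4-methoxyphenyl)-1-benzofuran-6-carbaldehyde
Conditions: activated MnO2 (excess), CH2Cl2–acetone, rt
Reagents that add atoms: none
Why: Selective benzylic alcohol oxidation with MnO2, which stops at the aldehyde and is routine for hydroxybenzyl alcohols, and here the phenol sits meta to the carbinol so no quinone methide can form.

Step 7
Reactants: 15 3-(3,5-dimethoxyphenyl)-4-hydroxy-2-(4-methoxyphenyl)-1-benzofuran-6-carbaldehyde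
Product: 16 3-(3,5-dihydroxyphenyl)-4-hydroxy-2-(4-hydroxyphenyl)-1-benzofuran-6-carbaldehyde (target)
Conditions: BBr3 (8 equiv), CH2Cl2, −78 °C to rt; then ice–water
Reagents that add atoms: none
Why: Lewis-acid aryl methyl ether cleavage, in which BBr3 binds each ether oxygen and bromide removes the methyl group, the aryl borates and the boron-complexed aldehyde are hydrolysed on aqueous work-up as is well established for methoxybenzaldehydes, and the fully aromatic benzofuran offers no acid-labile benzylic C–O bond.

**Compound list**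
1 | 4,5-dibromofuran-2-carbaldehyde | O=Cc1cc(Br)c(Br)o1 | starting material
2 | 4-methoxyphenylboronic acid | COc1ccc(B(O)O)cc1 | starting material
3 | 4-bromo-5-(4-methoxyphenyl)furan-2-carbaldehyde | O=Cc1cc(Br)c(-c2ccc(OC)cc2)o1 | intermediate
4 | 3,5-dimethoxyphenylboronic acid | COc1cc(B(O)O)cc(OC)c1 | starting material
5 | 4-(3,5-dimethoxyphenyl)-5-(4-methoxyphenyl)furan-2-carbaldehyde | O=Cc1cc(-c2cc(OC)cc(OC)c2)c(-c2ccc(OC)cc2)o1 | intermediate
6 | dimethyl succinate | COC(=O)CCC(=O)OC | starting material
7 | methyl 2-[4-(3,5-dimethoxyphenyl)-5-(4-methoxyphenyl)furan-2-yl]-5-oxooxolane-3-carboxylate (transient, racemic diastereomer mixture) | COC(=O)C1CC(=O)OC1c1cc(-c2cc(OC)cc(OC)c2)c(-c2ccc(OC)cc2)o1 | intermediate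
8 | (3E)-4-[4-(3,5-dimethoxyphenyl)-5-(4-methoxyphenyl)furan-2-yl]-3-(methoxycarbonyl)but-3-enoic acid | OC(=O)C/C(C(=O)OC)=C\c1cc(-c2cc(OC)cc(OC)c2)c(-c2ccc(OC)cc2)o1 | intermediate
9 | acetic (3E)-4-[4-(3,5-dimethoxyphenyl)-5-(4-methoxyphenyl)furan-2-yl]-3-(methoxycarbonyl)but-3-enoic anhydride (transient) | CC(=O)OC(=O)C/C(C(=O)OC)=C\c1cc(-c2cc(OC)cc(OC)c2)c(-c2ccc(OC)cc2)o1 | intermediate
10 | methyl (2E)-2-{[4-(3,5-dimethoxyphenyl)-5-(4-methoxyphenyl)furan-2-yl]methylidene}-4-oxobut-3-enoate (dienyl ketene, transient) | O=C=C/C(C(=O)OC)=C\c1cc(-c2cc(OC)cc(OC)c2)c(-c2ccc(OC)cc2)o1 | intermediate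
11 | methyl 3-(3,5-dimethoxyphenyl)-2-(4-methoxyphenyl)-4-oxo-3a,4-dihydro-1-benzofuran-6-carboxylate (transient, racemic at C3a) | COC(=O)C1=CC(=O)C2C(=C1)OC(-c1ccc(OC)cc1)=C2-c1cc(OC)cc(OC)c1 | intermediate
12 | methyl 3-(3,5-dimethoxyphenyl)-4-hydroxy-2-(4-methoxyphenyl)-1-benzofuran-6-carboxylate (transient) | COC(=O)c1cc(O)c2c(-c3cc(OC)cc(OC)c3)c(-c3ccc(OC)cc3)oc2c1 | intermediate
13 | methyl 4-acetoxy-3-(3,5-dimethoxyphenyl)-2-(4-methoxyphenyl)-1-benzofuran-6-carboxylate | COC(=O)c1cc(OC(C)=O)c2c(-c3cc(OC)cc(OC)c3)c(-c3ccc(OC)cc3)oc2c1 | intermediate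
14 | 3-(3,5-dimethoxyphenyl)-6-(hydroxymethyl)-2-(4-methoxyphenyl)-1-benzofuran-4-ol | OCc1cc(O)c2c(-c3cc(OC)cc(OC)c3)c(-c3ccc(OC)cc3)oc2c1 | intermediate
15 | 3-(3,5-dimethoxyphenyl)-4-hydroxy-2-(4-methoxyphenyl)-1-benzofuran-6-carbaldehyde | O=Cc1cc(O)c2c(-c3cc(OC)cc(OC)c3)c(-c3ccc(OC)cc3)oc2c1 | intermediate
16 | 3-(3,5-dihydroxyphenyl)-4-hydroxy-2-(4-hydroxyphenyl)-1-benzofuran-6-carbaldehyde (CNP0078653.0) | O=Cc1cc(O)c2c(-c3cc(O)cc(O)c3)c(-c3ccc(O)cc3)oc2c1 | target

Total step count: 7
Longest linear sequence: 7 steps (1 to 16)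

**Steps most likely to fail**

Step 4. The aryl group on the neighbouring furan carbon crowds the β-carbon that has to be attacked. Ring closure may therefore become slower than oligomerisation of the ketene and breakdown of the electron-rich furan in the hot medium. The fallback exchanges the order of arylation and benzannulation, so that the ring closes next to a bromine atom instead of an aryl group.
- It sets out from 3. Stobbe condensation with 6 (t-BuOK, t-BuOH) should give (3E)-4-[4-bromo-5-(4-methoxyphenyl)furan-2-yl]-3-(methoxycarbonyl)but-3-enoic acid F1.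
- Closure with Ac2O–NaOAc should then give methyl 4-acetoxy-3-bromo-2-(4-methoxyphenyl)-1-benzofuran-6-carboxylate F2.
- Suzuki–Miyaura coupling of F2 with 4 (Pd(OAc)2, SPhos, anhydrous K3PO4, toluene) brings the sequence back to the route at 13.

Step 7. The boron-complexed aldehyde is a strong electrophile and the resorcinol ring being unmasked is a strong nucleophile. Intermolecular Friedel–Crafts hydroxyalkylation to oligomers may consume material, or cleavage may stay incomplete if the reaction is stopped early. The fallback removes the methyl ethers before the aldehyde exists and replaces them with silyl ethers that are cleaved by fluoride. This also keeps free phenols out of the MnO2 oxidation.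
- It sets out from 13. BBr3 in CH2Cl2 followed by warm methanol, which also transesterifies the acetate away, should give methyl 3-(3,5-dihydroxyphenyl)-4-hydroxy-2-(4-hydroxyphenyl)-1-benzofuran-6-carboxylate F3.
- TBSCl and imidazole in DMF should give methyl 4-(tert-butyldimethylsilyloxy)-3-[3,5-bis(tert-butyldimethylsilyloxy)phenyl]-2-[4-(tert-butyldimethylsilyloxy)phenyl]-1-benzofuran-6-carboxylate F4.
- i-Bu2AlH in CH2Cl2 should give {4-(tert-butyldimethylsilyloxy)-3-[3,5-bis(tert-butyldimethylsilyloxy)phenyl]-2-[4-(tert-butyldimethylsilyloxy)phenyl]-1-benzofuran-6-yl}methanol F5.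
- MnO2 should give 4-(tert-butyldimethylsilyloxy)-3-[3,5-bis(tert-butyldimethylsilyloxy)phenyl]-2-[4-(tert-butyldimethylsilyloxy)phenyl]-1-benzofuran-6-carbaldehyde F6.
- Et3N·3HF in THF then returns to the route at 16.

Step 3. The donor-substituted furaldehyde is a sluggish electrophile, so self-condensation of the succinate may compete. The eliminative lactone opening may also show poor E/Z selectivity, leaving part of the material in the geometry that cannot cyclise. The fallback builds the alkene by a Horner–Wadsworth–Emmons olefination with a succinate whose two esters are differentiated.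
- Trimethyl phosphonoacetate is alkylated with tert-butyl bromoacetate (NaH, THF) to give 4-tert-butyl 1-methyl 2-(dimethoxyphosphoryl)butanedioate F7.
- Setting out from 5, the sodium salt of F7 should give, with high E selectivity, 4-tert-butyl 1-methyl (2E)-2-{[4-(3,5-dimethoxyphenyl)-5-(4-methoxyphenyl)furan-2-yl]methylidene}butanedioate F8.
- CF3CO2H in CH2Cl2 removes only the tert-butyl ester and returns to the route at 8.

**Further compounds**
F1 | step 4 | (3E)-4-[4-bromo-5-(4-methoxyphenyl)furan-2-yl]-3-(methoxycarbonyl)but-3-enoic acid | OC(=O)C/C(C(=O)OC)=C\c1cc(Br)c(-c2ccc(OC)cc2)o1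
F2 | step 4 | methyl 4-acetoxy-3-bromo-2-(4-methoxyphenyl)-1-benzofuran-6-carboxylate | COC(=O)c1cc(OC(C)=O)c2c(Br)c(-c3ccc(OC)cc3)oc2c1
F3 | step 7 | methyl 3-(3,5-dihydroxyphenyl)-4-hydroxy-2-(4-hydroxyphenyl)-1-benzofuran-6-carboxylate | COC(=O)c1cc(O)c2c(-c3cc(O)cc(O)c3)c(-c3ccc(O)cc3)oc2c1
F4 | step 7 | methyl 4-(tert-butyldimethylsilyloxy)-3-[3,5-bis(tert-butyldimethylsilyloxy)phenyl]-2-[4-(tert-butyldimethylsilyloxy)phenyl]-1-benzofuran-6-carboxylate | COC(=O)c1cc(O[Si](C)(C)C(C)(C)C)c2c(-c3cc(O[Si](C)(C)C(C)(C)C)cc(O[Si](C)(C)C(C)(C)C)c3)c(-c3ccc(O[Si](C)(C)C(C)(C)C)cc3)oc2c1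
F5 | step 7 | {4-(tert-butyldimethylsilyloxy)-3-[3,5-bis(tert-butyldimethylsilyloxy)phenyl]-2-[4-(tert-butyldimethylsilyloxy)phenyl]-1-benzofuran-6-yl}methanol | OCc1cc(O[Si](C)(C)C(C)(C)C)c2c(-c3cc(O[Si](C)(C)C(C)(C)C)cc(O[Si](C)(C)C(C)(C)C)c3)c(-c3ccc(O[Si](C)(C)C(C)(C)C)cc3)oc2c1
F6 | step 7 | 4-(tert-butyldimethylsilyloxy)-3-[3,5-bis(tert-butyldimethylsilyloxy)phenyl]-2-[4-(tert-butyldimethylsilyloxy)phenyl]-1-benzofuran-6-carbaldehyde | O=Cc1cc(O[Si](C)(C)C(C)(C)C)c2c(-c3cc(O[Si](C)(C)C(C)(C)C)cc(O[Si](C)(C)C(C)(C)C)c3)c(-c3ccc(O[Si](C)(C)C(C)(C)C)cc3)oc2c1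
F7 | step 3 | 4-tert-butyl 1-methyl 2-(dimethoxyphosphoryl)butanedioate | COC(=O)C(CC(=O)OC(C)(C)C)P(=O)(OC)OC
F8 | step 3 | 4-tert-butyl 1-methyl (2E)-2-{[4-(3,5-dimethoxyphenyl)-5-(4-methoxyphenyl)furan-2-yl]methylidene}butanedioate | CC(C)(C)OC(=O)C/C(C(=O)OC)=C\c1cc(-c2cc(OC)cc(OC)c2)c(-c2ccc(OC)cc2)o1
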